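**Retrosynthetic overview**
1. Target ⇒ desilylation and oxidation of a side-chain carbinol; the α-ketol comes from a vicinal diol made by syn-dihydroxylation of an exocyclic tridecylidene alkene, anti to both flanking ring oxygens.
2. The alkylidene cyclopentenyl acetate ⇒ acetylation and cis-selective 1,2-reduction of a cross-conjugated 5-alkylidene-4-silyloxycyclopent-2-enone ⇒ dehydration of a β-hydroxy ketone.
3. Key C–C disconnection (ring carbon to side-chain C1'): intermolecular aldol addition of the α'-lithium enolate of (S)-4-(TBSO)cyclopent-2-enone to tridecanal.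
4. The silyloxy enone ⇐ commercial (1S,4R)-cis-4-acetoxycyclopent-2-en-1-ol by silylation, deacetylation and oxidation; this is the source of absolute configuration.
5. Rings: the single cyclopentene ring is never built; it is carried intact from the chiral-pool monoacetate.

Assumption: (1S,4R)-cis-4-acetoxycyclopent-2-en-1-ol and tridecanal are taken as catalogue items; the side-chain carbon attached to the ring is called C1'.

**Step 1**
Reactants: 1 (1S,4R)-cis-4-acetoxycyclopent-2-en-1-ol
Product: 2 (1R,4S)-4-[(tert-butyldimethylsilyl)oxy]cyclopent-2-en-1-yl acetate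
Conditions: TBSCl, imidazole, DMF, 0 °C → rt
Reagents that add atoms: tert-butyldimethylsilyl chloride (TBSCl), CC(C)(C)[Si](C)(C)Cl
Why: Imidazole-promoted O-silylation of the free allylic alcohol touches no stereocentre and leaves the acetate intact.

**Step 2**
Reactants: 2 (1R,4S)-4-[(tert-butyldimethylsilyl)oxy]cyclopent-2-en-1-yl acetate
Product: 3 (1R,4S)-4-[(tert-butyldimethylsilyl)oxy]cyclopent-2-en-1-ol
Conditions: K2CO3 (0.2 equiv), MeOH, 0 °C → rt
Reagents that add atoms: none
Why: Base-catalysed transesterification (methanolysis) removes the acetate, while a secondary TBS ether is stable to K2CO3/MeOH.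

**Step 3**
Reactants: 3 (1R,4S)-4-[(tert-butyldimethylsilyl)oxy]cyclopent-2-en-1-ol
Product: 4 (4S)-4-[(tert-butyldimethylsilyl)oxy]cyclopent-2-en-1-one
Conditions: Dess–Martin periodinane, CH2Cl2, 0 °C → rt
Reagents that add atoms: none
Why: Dess–Martin oxidation of the allylic alcohol gives the enone under non-basic conditions that do not endanger the β-silyloxy group or its stereocentre.

**Step 4**
Reactants: 4 (4S)-4-[(tert-butyldimethylsilyl)oxy]cyclopent-2-en-1-one; 5 tridecanal
Product: 7 (4R,5S)-4-[(tert-butyldimethylsilyl)oxy]-5-(1-hydroxytridecyl)cyclopent-2-en-1-one (C1' epimers), via lithium dienolate 6 (not isolated)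
Conditions: LiN(iPr)2 (LDA, 1.1 equiv), THF, −78 °C; then 5, −78 °C; sat. aq NH4Cl, −78 °C
Reagents that add atoms: none
Why: Kinetic α'-deprotonation gives the cross-conjugated lithium enolate, which undergoes intermolecular aldol addition to the aldehyde on the face opposite the adjacent OTBS group (4,5-trans); the C1' carbinol forms as a mixture that is erased later.

**Step 5**
Reactants: 7 (4R,5S)-4-[(tert-butyldimethylsilyl)oxy]-5-(1-hydroxytridecyl)cyclopent-2-en-1-one
Product: 9 (4R,5E)-4-[(tert-butyldimethylsilyl)oxy]-5-tridecylidenecyclopent-2-en-1-one, via secondary mesylate 8 (not isolated)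
Conditions: MsCl, Et3N (4 equiv), CH2Cl2, −10 °C → rt
Reagents that add atoms: none
Why: Mesylation followed by E1cB elimination expels the exocyclic mesylate (loss of the ring silyloxide would require a cyclopentadienone) and gives the cross-conjugated dienone mainly as the E isomer; either geometry converges after step 9.

**Step 6**
Reactants: 9 (4R,5E)-4-[(tert-butyldimethylsilyl)oxy]-5-tridecylidenecyclopent-2-en-1-one
Product: 10 (1S,4R,5Z)-4-[(tert-butyldimethylsilyl)oxy]-5-tridecylidenecyclopent-2-en-1-ol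
Conditions: NaBH4, CeCl3·7H2O, MeOH, −78 °C
Reagents that add atoms: none
Why: Luche 1,2-reduction delivers hydride to the face of the flat dienone opposite the OTBS group, so the new (1S) carbinol is cis to the silyl ether (the alkene geometry is unchanged; only the descriptor changes).

**Step 7**
Reactants: 10 (1S,4R,5Z)-4-[(tert-butyldimethylsilyl)oxy]-5-tridecylidenecyclopent-2-en-1-ol
Product: 11 (1S,4R,5Z)-4-[(tert-butyldimethylsilyl)oxy]-5-tridecylidenecyclopent-2-en-1-yl acetate
Conditions: Ac2O, pyridine, DMAP (cat.), CH2Cl2, 0 °C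
Reagents that add atoms: acetic anhydride, CC(=O)OC(C)=O
Why: DMAP-catalysed O-acylation with retention installs the acetate on the only free hydroxyl, before any other hydroxyl exists.

**Step 8**
Reactants: 11 (1S,4R,5Z)-4-[(tert-butyldimethylsilyl)oxy]-5-tridecylidenecyclopent-2-en-1-yl acetate
Product: 12 (1S,4R,5R)-4-[(tert-butyldimethylsilyl)oxy]-5-hydroxy-5-[(1S)-1-hydroxytridecyl]cyclopent-2-en-1-yl acetate
Conditions: OsO4 (4 mol %), NMO (1.1 equiv), acetone/H2O 8:1, 0 °C → rt; aq Na2S2O3
Reagents that add atoms: osmium tetroxide, O=[Os](=O)(=O)=O; N-methylmorpholine N-oxide (NMO), C[N+]1([O-])CCOCC1; water, O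
Why: Upjohn syn-dihydroxylation with about one equivalent of oxidant should favour the more electron-rich trisubstituted exocyclic alkene over the cis-disubstituted ring alkene, and attack opposite the cis-disposed OAc and OTBS groups places the new tertiary hydroxyl trans to both.

**Step 9**
Reactants: 12 (1S,4R,5R)-4-[(tert-butyldimethylsilyl)oxy]-5-hydroxy-5-[(1S)-1-hydroxytridecyl]cyclopent-2-en-1-yl acetate
Product: 13 (1S,4R,5R)-4-[(tert-butyldimethylsilyl)oxy]-5-hydroxy-5-tridecanoylcyclopent-2-en-1-yl acetate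
Conditions: IBX (2 equiv), DMSO, rt
Reagents that add atoms: none
Why: IBX oxidation converts the secondary alcohol of the vicinal diol into the ketone without glycol cleavage, the tertiary alcohol being inert, and removes the C1' stereocentre.

**Step 10**
Reactants: 13 (1S,4R,5R)-4-[(tert-butyldimethylsilyl)oxy]-5-hydroxy-5-tridecanoylcyclopent-2-en-1-yl acetate
Product: 14 (1S,4R,5S)-4,5-dihydroxy-5-tridecanoylcyclopent-2-en-1-yl acetate
Conditions: HF·pyridine, pyridine, THF, 0 °C → rt
Reagents that add atoms: none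
Why: Fluoride-mediated desilylation under buffered, weakly acidic conditions frees the secondary allylic alcohol without the acetate migration or α-ketol rearrangement that a basic fluoride source could trigger.

**Compound list**
1 | (1S,4R)-cis-4-acetoxycyclopent-2-en-1-ol [= (1R,4S)-4-hydroxycyclopent-2-en-1-yl acetate] | O[C@@H]1C=C[C@H](OC(C)=O)C1 | starting material
2 | (1R,4S)-4-[(tert-butyldimethylsilyl)oxy]cyclopent-2-en-1-yl acetate | CC(C)(C)[Si](C)(C)O[C@@H]1C=C[C@H](OC(C)=O)C1 | intermediate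
3 | (1R,4S)-4-[(tert-butyldimethylsilyl)oxy]cyclopent-2-en-1-ol | CC(C)(C)[Si](C)(C)O[C@@H]1C=C[C@H](O)C1 | intermediate
4 | (4S)-4-[(tert-butyldimethylsilyl)oxy]cyclopent-2-en-1-one | CC(C)(C)[Si](C)(C)O[C@@H]1C=CC(=O)C1 | intermediate
5 | tridecanal | CCCCCCCCCCCCC=O | starting material
6 | lithium (3R)-3-[(tert-butyldimethylsilyl)oxy]cyclopenta-1,4-dien-1-olate (lithium dienolate of 4, formed in situ) | [Li]OC1=C[C@H](O[Si](C)(C)C(C)(C)C)C=C1 | intermediate
7 | (4R,5S)-4-[(tert-butyldimethylsilyl)oxy]-5-(1-hydroxytridecyl)cyclopent-2-en-1-one (4,5-trans; C1' epimers) | CCCCCCCCCCCCC(O)[C@H]1[C@H](O[Si](C)(C)C(C)(C)C)C=CC1=O | intermediate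
8 | 1-[(1R,5R)-5-[(tert-butyldimethylsilyl)oxy]-2-oxocyclopent-3-en-1-yl]tridecyl methanesulfonate (mesylate of 7, formed in situ) | CCCCCCCCCCCCC(OS(C)(=O)=O)[C@H]1[C@H](O[Si](C)(C)C(C)(C)C)C=CC1=O | intermediate
9 | (4R,5E)-4-[(tert-butyldimethylsilyl)oxy]-5-tridecylidenecyclopent-2-en-1-one (alkyl chain on the OTBS side) | CCCCCCCCCCCC/C=C1\[C@H](O[Si](C)(C)C(C)(C)C)C=CC1=O | intermediate
10 | (1S,4R,5Z)-4-[(tert-butyldimethylsilyl)oxy]-5-tridecylidenecyclopent-2-en-1-ol (OH cis to OTBS) | CCCCCCCCCCCC/C=C1\[C@H](O[Si](C)(C)C(C)(C)C)C=C[C@@H]1O | intermediate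
11 | (1S,4R,5Z)-4-[(tert-butyldimethylsilyl)oxy]-5-tridecylidenecyclopent-2-en-1-yl acetate | CCCCCCCCCCCC/C=C1\[C@H](O[Si](C)(C)C(C)(C)C)C=C[C@@H]1OC(C)=O | intermediate
12 | (1S,4R,5R)-4-[(tert-butyldimethylsilyl)oxy]-5-hydroxy-5-[(1S)-1-hydroxytridecyl]cyclopent-2-en-1-yl acetate | CCCCCCCCCCCC[C@H](O)[C@]1(O)[C@H](O[Si](C)(C)C(C)(C)C)C=C[C@@H]1OC(C)=O | intermediate
13 | (1S,4R,5R)-4-[(tert-butyldimethylsilyl)oxy]-5-hydroxy-5-tridecanoylcyclopent-2-en-1-yl acetate | CCCCCCCCCCCCC(=O)[C@]1(O)[C@H](O[Si](C)(C)C(C)(C)C)C=C[C@@H]1OC(C)=O | intermediate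
14 | (1S,4R,5S)-4,5-dihydroxy-5-tridecanoylcyclopent-2-en-1-yl acetate | CCCCCCCCCCCCC(=O)[C@]1(O)[C@H](O)C=C[C@@H]1OC(C)=O | target

**Totals**
Total step count: 10. Longest linear sequence: 10 steps, from 1 to 14; tridecanal 5 enters directly in step 4.

**Steps most likely to fail, with fallbacks**

Step 4 (aldol). The lithium dienolate carries a β-silyloxy group and may eliminate or self-condense, and it can be quenched by proton transfer from the enolisable aldehyde. The fallback replaces the hard lithium enolate by soft enolisation. It sets out from 4: Bu2BOTf and iPr2NEt in CH2Cl2 at −78 °C give the dibutylboron dienolate F1, which adds to 5 at −78 °C through a closed transition state, again anti to the OTBS group. Work-up with pH 7 buffer/MeOH returns to the route at 7.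

Step 8 (dihydroxylation). The ring alkene may compete with the exocyclic alkene, giving regioisomeric diol or tetrol; the selectivity argument rests on substitution pattern only. The fallback installs the tertiary oxygen by enolate oxidation, so that no alkene selectivity is needed. It sets out from 7:
- TESOTf and 2,6-lutidine give the triethylsilyl ether F2.
- NaN(SiMe3)2 in THF at −78 °C gives the sodium dienolate F3, which is trapped with 2-(phenylsulfonyl)-3-phenyloxaziridine (Davis reagent) on the face opposite the OTBS group to give the α-hydroxy enone F4.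
- Luche reduction (NaBH4, CeCl3·7H2O, MeOH, −78 °C), with hydride entering opposite the bulky side chain, gives the ring diol F5.
- Ac2O/pyridine acetylates only the secondary ring alcohol to give the acetate F6.
- PPTS in MeOH removes only the TES group to give the diol F7 (12 together with its C1' epimer).
- IBX oxidation as in step 9 returns to the route at 13.

Step 10 (final desilylation). The TBS ether sits next to the quaternary centre and may cleave slowly; forcing conditions risk acetate migration or hydrolysis and α-ketol rearrangement. The fallback exchanges the silyl group for a more labile one while the molecule is still robust. It sets out from 11: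
- TBAF buffered with AcOH in THF at 0 °C gives the allylic alcohol F8.
- TESCl and imidazole give the triethylsilyl ether F9.
- OsO4/NMO as in step 8 gives the diol F10.
- IBX as in step 9 gives the ketol F11.
- AcOH/THF/H2O (3:1:1) at rt removes the TES ether and returns to the route at the target 14.

**Further compounds**
F1 | step 4 | dibutyl{[(3R)-3-[(tert-butyldimethylsilyl)oxy]cyclopenta-1,4-dien-1-yl]oxy}borane (dibutylboron dienolate of 4) | CCCCB(CCCC)OC1=C[C@H](O[Si](C)(C)C(C)(C)C)C=C1
F2 | step 8 | (4R,5S)-4-[(tert-butyldimethylsilyl)oxy]-5-[1-(triethylsilyloxy)tridecyl]cyclopent-2-en-1-one | CCCCCCCCCCCCC(O[Si](CC)(CC)CC)[C@H]1[C@H](O[Si](C)(C)C(C)(C)C)C=CC1=O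
F3 | step 8 | sodium (3R)-3-[(tert-butyldimethylsilyl)oxy]-2-[1-(triethylsilyloxy)tridecyl]cyclopenta-1,4-dien-1-olate (sodium dienolate of F2) | [Na]OC1=C(C(CCCCCCCCCCCC)O[Si](CC)(CC)CC)[C@H](O[Si](C)(C)C(C)(C)C)C=C1
F4 | step 8 | (4R,5S)-4-[(tert-butyldimethylsilyl)oxy]-5-hydroxy-5-[1-(triethylsilyloxy)tridecyl]cyclopent-2-en-1-one | CCCCCCCCCCCCC(O[Si](CC)(CC)CC)[C@]1(O)[C@H](O[Si](C)(C)C(C)(C)C)C=CC1=O
F5 | step 8 | (1S,2S,5R)-5-[(tert-butyldimethylsilyl)oxy]-1-[1-(triethylsilyloxy)tridecyl]cyclopent-3-ene-1,2-diol | CCCCCCCCCCCCC(O[Si](CC)(CC)CC)[C@]1(O)[C@H](O[Si](C)(C)C(C)(C)C)C=C[C@@H]1O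
F6 | step 8 | (1S,4R,5S)-4-[(tert-butyldimethylsilyl)oxy]-5-hydroxy-5-[1-(triethylsilyloxy)tridecyl]cyclopent-2-en-1-yl acetate | CCCCCCCCCCCCC(O[Si](CC)(CC)CC)[C@]1(O)[C@H](O[Si](C)(C)C(C)(C)C)C=C[C@@H]1OC(C)=O
F7 | step 8 | (1S,4R,5R)-4-[(tert-butyldimethylsilyl)oxy]-5-hydroxy-5-(1-hydroxytridecyl)cyclopent-2-en-1-yl acetate (C1' epimers) | CCCCCCCCCCCCC(O)[C@]1(O)[C@H](O[Si](C)(C)C(C)(C)C)C=C[C@@H]1OC(C)=O
F8 | step 10 | (1S,4R,5E)-4-hydroxy-5-tridecylidenecyclopent-2-en-1-yl acetate | CCCCCCCCCCCC/C=C1\[C@H](O)C=C[C@@H]1OC(C)=O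
F9 | step 10 | (1S,4R,5Z)-4-(triethylsilyloxy)-5-tridecylidenecyclopent-2-en-1-yl acetate | CCCCCCCCCCCC/C=C1\[C@H](O[Si](CC)(CC)CC)C=C[C@@H]1OC(C)=O
F10 | step 10 | (1S,4R,5R)-5-hydroxy-5-[(1S)-1-hydroxytridecyl]-4-(triethylsilyloxy)cyclopent-2-en-1-yl acetate | CCCCCCCCCCCC[C@H](O)[C@]1(O)[C@H](O[Si](CC)(CC)CC)C=C[C@@H]1OC(C)=O
F11 | step 10 | (1S,4R,5R)-5-hydroxy-5-tridecanoyl-4-(triethylsilyloxy)cyclopent-2-en-1-yl acetate | CCCCCCCCCCCCC(=O)[C@]1(O)[C@H](O[Si](CC)(CC)CC)C=C[C@@H]1OC(C)=O
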